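All runs were generated by integration with constants of no real substance, and the scatter is random.

Saturday's run on this flask is slow: it stops at 5.00 h with 18.8% of the substrate lost, yet the flask is asked about at 25 h, so a few slow rows must be stretched a long way.

common to all: substrate 0.25 M; gas phase 56 mM (held)

| flask | protic impurity | remark | time |
|---|---|---|---|
| Saturday's | 0.025 M | the very flask that is asked about, followed so far |  |
| flask | 0.0250 M |  | 25 h |

Saturday's run (percent of the substrate charged)

| time / h | target / % | substrate / % |
|---|---|---|
| 0.833 | 0.8 | 97.7 |
| 1.50 | 0.8 | 94.9 |
| 2.50 | 2.9 | 91.0 |
| 3.00 | 2.9 | 89.2 |
| 4.00 | 5.8 | 85.2 |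
| 5.00 | 6.4 | 81.2 |

(each reading ± 0.5 percentage points)

- the analysis behind the earlier runs scatters by 0.5 percentage points, standard deviation
- at the start none of the gas phase is in solution

1. amount of target at 25 h, in percent of the substrate charged
2. concentration of dissolved gas in solution at 6.0 h, in percent of saturation
3. the change that raises the amount of target at 25 h, in percent of the substrate charged most ("none" if none brings more than 2 percentage points) (summer / dawn / none)
4. amount of target at 25 h, in percent of the substrate charged, after dawn

- summer: doubling the transfer coefficient of the gas phase, all else as stated
- dawn: doubling the saturation concentration of gas phase, all else as stated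

Read Saturday's table column against column. In its last row, divide target by substrate lost: this target share, the apparent selectivity, reads 34.0%. Then go up to the row at 2.50 h, where the same division reads 32.2%. Between these rows no climb shows beyond the scatter of 0.5 percentage points per reading, so treat the share as constant and count the remaining lost substrate as going somewhere neither column shows.

Now read the substrate column. Taken as a first-order fall, its last row gives c(substrate) a rate of 0.0417 h⁻¹, a half-life of 16.6 h. This is a choice, since a straight line fits these rows too. Stretched over 25 h, this rate reckons 35.3% of the substrate left in this flask, and the share turns the reckoned loss into 22.0% of target. Commit to that figure. Dissolved gas stands in neither column, so leave its level and the two changes unreckoned.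

The forecast differs, with 72% of target, 7% of saturation, dawn as the best change and 92% after it, and it reads the rows otherwise: “The target lags the substrate loss, which suggests an intermediate”.

The simulation gives 20.2% of target, c(dissolved gas) at 50.7% of saturation at 6.0 h, dawn as the best change (9 points against 3.5 points for summer), and 29.2% after it.

    substrate → side product (k = 7.10 × 10⁻⁶ s⁻¹)
    2 dissolved gas → self-condensation product (k = 6.10 × 10⁻⁴ M⁻¹ s⁻¹)
    target ⇌ isomer of the product (K = 2.80, k = 1.30 × 10⁻⁵ s⁻¹)
    dissolved gas + protic impurity → quenched reagent (k = 0.00320 M⁻¹ s⁻¹)
    gas phase ⇌ dissolved gas, rate k5*(csat - [dissolved gas]) (kL = 1.10 × 10⁻⁴ s⁻¹)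
    substrate + dissolved gas → target (k = 2.20 × 10⁻⁴ M⁻¹ s⁻¹)

At 25 h the same division on this flask gives 28.4%, lower than the share carried from Saturday's table, with the isomer of the product at 13.2%. By the forward step alone, target then has a half-life of 15 h, shorter than the 25 h of the run.

For the neighbour flask read at 6.0 h, the rate gives 77.9% of substrate and the share then gives 7.53% of target. Computed, that flask holds 77.6% of substrate and 7.83% of target.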